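The spiro-dihydropyran is cut by a retro-hetero-Diels–Alder reaction into a 2-substituted acrolein on a cis-fused methylene-decalin and an α-methylene lactone. Everything rests on ring A (C1–C5, C10) of the decalin half: it is first closed as a cyclopentanone (C4, C2, C1, C10, C5), where the cis C5–C10 fusion is the thermodynamically favoured one, and is then enlarged in one operation by insertion of C3 between C4 and C2 with a silyl diazoalkane. This transfers the cis fusion into the six-membered ring, where equilibration could not secure it. The precursor is a cis-hydrindanone with an isopropenyl group, three steps from (S)-carvone.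

Key step: step 4

Remark (assumption): the α-methylene lactone partner of the last step is a natural product that can be bought and is used as such.
Atom labels: eudesmane numbering for the methylene-decalin half (ring A = C1–C5, C10; ring B = C5–C10; C14 = methyl on C10; C15 = exocyclic CH2 on C4; C11–C13 = side chain on C7); primed numbers for the lactone half.

Step 1
Reactants: 1 (S)-(+)-carvone
Product: 2 (2S,5S)-dihydrocarvone
Conditions: Zn dust, KOH, EtOH–H2O, reflux
Reagents that add atoms: none
Why: Dissolving-zinc conjugate reduction saturates only the enone C=C and leaves the isopropenyl group and the C7 stereocentre untouched; the new methyl-bearing centre forms as a trans/cis mixture that does not matter, because this carbon becomes the sp2 enamine carbon in step 2.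

Step 2
Reactants: 2 (2S,5S)-dihydrocarvone; 3 (S)-1-phenylethylamine; 4 methyl acrylate
Product: 7 methyl 3-[(1R,4S)-1-methyl-2-oxo-4-(prop-1-en-2-yl)cyclohexyl]propanoate, via imine 5 (not isolated), via alkylated imine 6 (not isolated)
Conditions: TsOH (cat.), toluene, reflux, Dean–Stark; then 4, neat, 60 °C; then AcOH/H2O/THF, rt
Reagents that add atoms: water (O)
Why: d'Angelo asymmetric Michael addition, in which the imine reacts through its more substituted secondary enamine tautomer in an aza-ene-like transition state and the (S)-phenylethyl auxiliary directs the acrylate to the face anti to the isopropenyl group, so that the new quaternary C10 is (R) with C14 cis to the side chain, before aqueous acid returns the ketone and the amine.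

Step 3
Reactants: 7 methyl 3-[(1R,4S)-1-methyl-2-oxo-4-(prop-1-en-2-yl)cyclohexyl]propanoate
Product: 9 (3aR,6S,7aR)-3a-methyl-6-(prop-1-en-2-yl)octahydro-1H-inden-1-one, via cyclic methyl enol ether 8 (not isolated)
Conditions: TiCl3, LiAlH4, Et3N, DME, reflux, slow addition of 7; then 1 M HCl, THF, rt
Reagents that add atoms: water (O)
Why: McMurry keto ester cyclisation, in which low-valent titanium couples the ketone and ester carbonyl carbons (C5–C4 bond, five-membered ring) to the cyclic enol ether, whose acid hydrolysis protonates C5 and equilibrates this α-centre to the thermodynamically preferred cis-hydrindanone (C5–H cis to C14).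

Step 4
Reactants: 9 (3aR,6S,7aR)-3a-methyl-6-(prop-1-en-2-yl)octahydro-1H-inden-1-one
Product: 11 (4aS,7S,8aR)-4a-methyl-7-(prop-1-en-2-yl)octahydronaphthalen-1(2H)-one, via β-keto silane 10 (not isolated)
Conditions: Me3SiCHN2, BF3·OEt2, CH2Cl2, −78 to −30 °C; then wet SiO2, CH2Cl2, rt
Reagents that add atoms: (trimethylsilyl)diazomethane (C[Si](C)(C)C=[N+]=[N-])
Why: The BF3-activated C4 carbonyl of 9 is attacked by the nucleophilic carbon of the silyl diazoalkane, and the β-alkoxy diazonium ion loses N2 with 1,2-shift of the anti-periplanar C2 methylene from C4 to the new carbon C3, giving β-keto silane 10, which is protodesilylated on wet silica. The closest known reaction type is the Lewis acid promoted diazoalkane homologation of cycloalkanones (Tiffeneau–Demjanov-type ring enlargement). No ring is closed by cyclisation: ring A (C1–C5, C10) arises from the cyclopentanone ring (C4, C2, C1, C10, C5) by enlargement by one atom through a 1,2-alkyl shift. No lasting stereocentre is created (the silyl-bearing C3 is transient), and C5, C7 and C10 are bystanders, so the cis C5–C10 fusion fixed in 9 is carried into the decalin. The step needs migration of the CH2 carbon in preference to the ring-fusion methine C5 and a single homologation; the first is secured by the steric demand of the silyl diazoalkane, which favours shift of the less substituted α-carbon, the second by the hindered, less electrophilic β-keto silane. Low temperature and the non-basic work-up keep the epimerisable C5–H intact.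

Step 5
Reactants: 11 (4aS,7S,8aR)-4a-methyl-7-(prop-1-en-2-yl)octahydronaphthalen-1(2H)-one
Product: 12 (4aS,7S,8aR)-7-(3-hydroxyprop-1-en-2-yl)-4a-methyloctahydronaphthalen-1(2H)-one
Conditions: SeO2 (cat.), t-BuOOH, salicylic acid (cat.), CH2Cl2, rt
Reagents that add atoms: tert-butyl hydroperoxide (CC(C)(C)OO)
Why: Sharpless allylic hydroxylation (SeO2 ene reaction, then [2,3]-sigmatropic shift, with t-BuOOH as terminal oxidant) functionalises the methyl group of the only alkene under near-neutral conditions that should not enolise the C4 ketone; no stereocentre is formed.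

Step 6
Reactants: 12 (4aS,7S,8aR)-7-(3-hydroxyprop-1-en-2-yl)-4a-methyloctahydronaphthalen-1(2H)-one
Product: 13 2-[(2S,4aS,8aS)-4a-methyl-8-methylidenedecahydronaphthalen-2-yl]prop-2-en-1-ol
Conditions: Zn, CH2Br2, TiCl4 (pre-formed reagent, excess), THF/CH2Cl2, 0 °C to rt
Reagents that add atoms: dibromomethane (BrCBr)
Why: Takai–Lombardo methylenation, whose non-basic geminal dimetallic CH2 reagent converts the hindered, epimerisable C4 ketone into the exocyclic C4=C15 alkene without enolisation, so the cis C5 configuration is kept, and which tolerates the free hydroxyl group when used in excess.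

Step 7
Reactants: 13 2-[(2S,4aS,8aS)-4a-methyl-8-methylidenedecahydronaphthalen-2-yl]prop-2-en-1-ol
Product: 14 2-[(2S,4aS,8aS)-4a-methyl-8-methylidenedecahydronaphthalen-2-yl]prop-2-enal
Conditions: MnO2, CH2Cl2, rt
Reagents that add atoms: none
Why: MnO2 oxidises only the allylic primary alcohol to the 2-substituted acrolein and leaves the isolated alkene and all stereocentres untouched.

Step 8
Reactants: 14 2-[(2S,4aS,8aS)-4a-methyl-8-methylidenedecahydronaphthalen-2-yl]prop-2-enal; 15 (+)-alantolactone
Product: 16 target spiro-dihydropyran dimer CNP0108778.1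
Conditions: 15 (3 equiv), BHT (cat.), toluene, 140 °C, sealed tube
Reagents that add atoms: none
Why: Thermal hetero-Diels–Alder reaction with the enal (O=C12–C11=C13) as oxadiene and the C11'=C13' α-methylene lactone as 2π partner, of the type known from acrolein dimerisation and acrolein–acrylate additions (oxygen bonds to the carbonyl-bearing alkene carbon C11'); the only new stereocentre, spiro C11', should be set by addition to the convex lactone face syn to H7', and excess 15 suppresses self-dimerisation of 14.

Compound list
1 | (S)-(+)-carvone, (5S)-2-methyl-5-(prop-1-en-2-yl)cyclohex-2-en-1-one | CC1=CC[C@@H](CC1=O)C(C)=C | starting material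
2 | (2S,5S)-dihydrocarvone, trans isomer shown; the 2-epimer formed alongside converges in step 2 | O=C1[C@@H](C)CC[C@H](C(C)=C)C1 | intermediate
3 | (S)-1-phenylethylamine | C[C@H](N)c1ccccc1 | starting material
4 | methyl acrylate | C=CC(=O)OC | starting material
5 | N-[(S)-1-phenylethyl] imine of 2 (ring methyl centre and C=N geometry not fixed) | C[C@H](N=C1C(C)CC[C@H](C(C)=C)C1)c1ccccc1 | intermediate
6 | N-[(S)-1-phenylethyl] imine of keto ester 7 | C[C@H](N=C1[C@@](C)(CCC(=O)OC)CC[C@H](C(C)=C)C1)c1ccccc1 | intermediate
7 | methyl 3-[(1R,4S)-1-methyl-2-oxo-4-(prop-1-en-2-yl)cyclohexyl]propanoate (methyl cis to isopropenyl) | O=C1[C@@](C)(CCC(=O)OC)CC[C@H](C(C)=C)C1 | intermediate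
8 | (5S,7aR)-3-methoxy-7a-methyl-5-(prop-1-en-2-yl)-2,4,5,6,7,7a-hexahydro-1H-indene (enol ether C4=C5) | COC=1CC[C@@]2(C)CC[C@H](C(C)=C)CC=12 | intermediate
9 | (3aR,6S,7aR)-3a-methyl-6-(prop-1-en-2-yl)octahydro-1H-inden-1-one, cis-fused | O=C1CC[C@@]2(C)CC[C@H](C(C)=C)C[C@@H]12 | intermediate
10 | 2-(trimethylsilyl) derivative of 11 (silicon on C3, configuration at C3 not fixed) | O=C1C([Si](C)(C)C)CC[C@@]2(C)CC[C@H](C(C)=C)C[C@@H]12 | intermediate
11 | (4aS,7S,8aR)-4a-methyl-7-(prop-1-en-2-yl)octahydronaphthalen-1(2H)-one, cis-fused | O=C1CCC[C@@]2(C)CC[C@H](C(C)=C)C[C@@H]12 | intermediate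
12 | (4aS,7S,8aR)-7-(3-hydroxyprop-1-en-2-yl)-4a-methyloctahydronaphthalen-1(2H)-one | O=C1CCC[C@@]2(C)CC[C@H](C(=C)CO)C[C@@H]12 | intermediate
13 | 2-[(2S,4aS,8aS)-4a-methyl-8-methylidenedecahydronaphthalen-2-yl]prop-2-en-1-ol (cis-fused; ent-5-epi-β-costol) | C=C1CCC[C@@]2(C)CC[C@H](C(=C)CO)C[C@@H]12 | intermediate
14 | 2-[(2S,4aS,8aS)-4a-methyl-8-methylidenedecahydronaphthalen-2-yl]prop-2-enal (cis-fused; ent-5-epi-β-costal) | C=C1CCC[C@@]2(C)CC[C@H](C(=C)C=O)C[C@@H]12 | intermediate
15 | (+)-alantolactone, (3aR,5S,8aR,9aR)-5,8a-dimethyl-3-methylidene-3a,5,6,7,8,8a,9,9a-octahydronaphtho[2,3-b]furan-2(3H)-one | C=C1C(=O)O[C@@H]2C[C@@]3(C)CCC[C@H](C)C3=C[C@H]12 | starting material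
16 | CNP0108778.1, spiro-dihydropyran adduct of 14 and 15 | C=C1CCC[C@@]2(C)CC[C@H](C3=CO[C@@]4(CC3)C(=O)O[C@@H]3C[C@@]5(C)CCC[C@H](C)C5=C[C@@H]34)C[C@@H]12 | target

Total step count: 8. Longest linear sequence: 8 steps (1 to 16); compound 15 enters in the last step.

Steps most likely to fail

Step 4 (key step). What may go wrong: the ring-fusion carbon C5 migrates instead of C2 (wrong regiochemistry of the 1,2-shift), a second homologation takes place, or the cis fusion is lost by enolisation during desilylation. Fallback with fixed regiochemistry (Ito–Saegusa ring enlargement), setting out from 9 and returning at 11: kinetic deprotonation on the CH2 side (LDA, Me3SiCl, THF, −78 °C) gives the silyl enol ether F1; Et2Zn/CH2I2 (1 equiv, 0 °C) cyclopropanates the electron-rich enol ether to the siloxycyclopropane F2; FeCl3 in DMF opens the internal C4–C2 bond to the ring-enlarged β-chloro ketone F3; NaOAc in MeOH eliminates HCl to the enone F4; conjugate reduction with [(Ph3P)CuH]6 gives 11.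

Step 3. What may go wrong: intermolecular pinacol coupling of the hindered ketone or simple reduction outruns the ketone–ester coupling. Fallback from 7, returning at 9: LiAlH4 reduces both carbonyl groups to the diol F5; Swern oxidation ((COCl)2, DMSO, Et3N) gives the keto aldehyde F6; SmI2 (THF, t-BuOH) closes the five-membered ring by intramolecular pinacol coupling to the cis-diol F7; TsOH in warm benzene ionises the tertiary C5 hydroxyl and a hydride shift from C4 (pinacol rearrangement) gives the ketone, which settles as cis-fused 9.

Step 8. What may go wrong: self-dimerisation of 14 and addition of its oxadiene to the more electron-rich exocyclic C4=C15 alkene of a second molecule compete with the cross-cycloaddition, and prolonged heating erodes the mass balance. Fallback from 12, returning at 16: the cycloaddition is moved before the methylenation, so that no second alkene is present. MnO2 oxidises 12 to the keto enal F8; heating F8 with excess 15 (toluene, 140 °C) gives the keto dimer F9; Zn/CH2Br2/TiCl4, which methylenates ketones in preference to lactones and without base, converts the C4 ketone of F9 into 16.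

Further compounds
F1 | step 4 | trimethylsilyl enol ether of 9 (C4=C2 enol ether) | C[Si](C)(C)OC1=CC[C@@]2(C)CC[C@H](C(C)=C)C[C@@H]12
F2 | step 4 | siloxycyclopropane from F1 (CH2 bridging C4 and C2) | C[Si](C)(C)OC12CC1C[C@@]3(C)CC[C@H](C(C)=C)C[C@@H]23
F3 | step 4 | β-chloro ketone (chlorine on C2 of the enlarged ring) | O=C1CC(Cl)C[C@@]2(C)CC[C@H](C(C)=C)C[C@@H]12
F4 | step 4 | enone (C4 ketone, C2=C3 alkene) | O=C1C=CC[C@@]2(C)CC[C@H](C(C)=C)C[C@@H]12
F5 | step 3 | diol from reduction of 7 | OCCC[C@@]1(C)CC[C@H](C(C)=C)CC1O
F6 | step 3 | keto aldehyde | O=CCC[C@@]1(C)CC[C@H](C(C)=C)CC1=O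
F7 | step 3 | hydrindane-1,7a-diol (pinacol product) | OC1CC[C@@]2(C)CC[C@H](C(C)=C)CC12O
F8 | step 8 | keto enal, 2-[(2S,4aS,8aR)-4a-methyl-8-oxodecahydronaphthalen-2-yl]prop-2-enal | O=C1CCC[C@@]2(C)CC[C@H](C(=C)C=O)C[C@@H]12
F9 | step 8 | keto dimer (16 with C4=O in place of C4=C15) | O=C1CCC[C@@]2(C)CC[C@H](C3=CO[C@@]4(CC3)C(=O)O[C@@H]3C[C@@]5(C)CCC[C@H](C)C5=C[C@@H]34)C[C@@H]12
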